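The route rests on disconnecting the aryl ether bond O1–C8a of ring C. O1 is the only atom that links the aromatic carbon C8a of ring A to the stereogenic carbon C2, so ring C can be closed there by a copper-catalysed intramolecular O-arylation that touches neither C2 nor C3 and carries a preset syn-(1R,2R) diol pair directly into the 2,3-cis (2R,3R) chroman in one operation. The precursor is an open-chain 1,3-diarylpropane-1,2-diol: free benzylic hydroxyl at the future C2, a triisopropylsilyl ether on the future O3, and a ring A bromide placed ortho to the benzylic methylene and meta to both benzyloxy groups.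

Key step: step 10

Remarks on the chemistry:
- Only a ring A bromide that is meta to both benzyloxy groups leads to the 5,7-dioxygenated chroman. Ring A is therefore entered by formylation of 1,3-bis(benzyloxy)-5-bromobenzene; ring bromination of a 3,5-bis(benzyloxy)benzyl alcohol would put the ring oxygens at C6 and C8.
- O3 carries a triisopropylsilyl and not a tert-butyldimethylsilyl ether. A small silyl group next to a caesium alkoxide at 110 °C can migrate from O3 to the benzylic oxygen, which would open the way to the five-membered ether.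
- Assumption: 1,3-bis(benzyloxy)-5-bromobenzene (the dibenzyl ether of 5-bromoresorcinol) is taken as a catalogue compound.

Step 1
Reactants: 1 1,3-bis(benzyloxy)-5-bromobenzene
Product: 3 2-bromo-4,6-bis(benzyloxy)benzaldehyde, via aryl iminium salt 2 (not isolated)
Conditions: POCl3, DMF, 0 °C to 75 °C; then H2O, rt
Reagents that add atoms: N,N-dimethylformamide CN(C)C=O (formyl carbon); water O (carbonyl oxygen)
Why: Vilsmeier–Haack formylation should go at the position next to bromine, which is ortho to one benzyloxy group and para to the other, in preference to the position flanked by both benzyloxy groups, and the minor 4-bromo-2,6-bis(benzyloxy) isomer is to be removed by crystallisation.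

Step 2
Reactants: 3 2-bromo-4,6-bis(benzyloxy)benzaldehyde
Product: 4 [2-bromo-4,6-bis(benzyloxy)phenyl]methanol
Conditions: NaBH4, THF/MeOH, 0 °C
Reagents that add atoms: none
Why: Borohydride reduction of an aromatic aldehyde is chemoselective and leaves the aryl bromide and the benzyl ethers untouched.

Step 3
Reactants: 4 [2-bromo-4,6-bis(benzyloxy)phenyl]methanol
Product: 5 2-bromo-4,6-bis(benzyloxy)benzyl bromide [1,5-bis(benzyloxy)-3-bromo-2-(bromomethyl)benzene]
Conditions: CBr4, PPh3, CH2Cl2, 0 °C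
Reagents that add atoms: carbon tetrabromide BrC(Br)(Br)Br
Why: Appel bromination converts the primary benzylic alcohol under neutral conditions, which suits an electron-rich benzylic bromide that would not tolerate acid and is to be used at once.

Step 4
Reactants: 6 glycolic acid
Product: 8 2-[(triisopropylsilyl)oxy]acetic acid, via bis-silylated glycolate 7 (not isolated)
Conditions: i-Pr3SiCl (2.2 equiv), imidazole, DMF, rt; then K2CO3, THF/H2O, rt; HCl to pH 3
Reagents that add atoms: triisopropylsilyl chloride CC(C)[Si](Cl)(C(C)C)C(C)C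
Why: Silylation of hydroxyl and carboxyl followed by mild-base cleavage of the far more labile silyl ester is the standard entry to O-silylglycolic acids.

Step 5
Reactants: 8 2-[(triisopropylsilyl)oxy]acetic acid; 9 (S)-4-benzyl-1,3-oxazolidin-2-one
Product: 11 (S)-4-benzyl-3-{2-[(triisopropylsilyl)oxy]acetyl}-1,3-oxazolidin-2-one, via mixed pivalic anhydride 10 (not isolated)
Conditions: t-BuCOCl, Et3N, THF, −20 °C to 0 °C; then 9, LiCl, rt
Reagents that add atoms: none
Why: N-acylation of an oxazolidinone by a mixed pivalic anhydride in the presence of LiCl and Et3N is a standard route to glycolyl imides, attack going at the unhindered glycolyl carbonyl.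

Step 6
Reactants: 11 (S)-4-benzyl-3-{2-[(triisopropylsilyl)oxy]acetyl}-1,3-oxazolidin-2-one; 5 2-bromo-4,6-bis(benzyloxy)benzyl bromide
Product: 13 (4S)-4-benzyl-3-{(2R)-3-[2-bromo-4,6-bis(benzyloxy)phenyl]-2-[(triisopropylsilyl)oxy]propanoyl}-1,3-oxazolidin-2-one, via sodium enolate 12 (not isolated)
Conditions: 11 (1.5 equiv), NaN(SiMe3)2, THF, −78 °C; then 5, −78 °C to −40 °C
Reagents that add atoms: none
Why: Evans glycolate alkylation, in which the chelated sodium (Z)-enolate is attacked by the reactive benzylic bromide on the face opposite the C4 benzyl group of the auxiliary, should set the (R) configuration at the silyloxy-bearing carbon (the future C3).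

Step 7
Reactants: 13 (4S)-4-benzyl-3-{(2R)-3-[2-bromo-4,6-bis(benzyloxy)phenyl]-2-[(triisopropylsilyl)oxy]propanoyl}-1,3-oxazolidin-2-one
Product: 14 (2R)-3-[2-bromo-4,6-bis(benzyloxy)phenyl]-N-methoxy-N-methyl-2-[(triisopropylsilyl)oxy]propanamide
Conditions: Me3Al, MeNH(OMe)·HCl, CH2Cl2, −10 °C to rt
Reagents that add atoms: N,O-dimethylhydroxylamine hydrochloride CNOC.Cl
Why: Aluminium amide transamination of an N-acyl oxazolidinone (Weinreb amide formation) is an established, non-epimerising cleavage that also returns the auxiliary.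

Step 8
Reactants: 15 4-bromo-1,2-bis(benzyloxy)benzene; 14 (2R)-3-[2-bromo-4,6-bis(benzyloxy)phenyl]-N-methoxy-N-methyl-2-[(triisopropylsilyl)oxy]propanamide
Product: 17 (2R)-1-[3,4-bis(benzyloxy)phenyl]-3-[2-bromo-4,6-bis(benzyloxy)phenyl]-2-[(triisopropylsilyl)oxy]propan-1-one, via arylmagnesium bromide 16 (not isolated)
Conditions: Mg, THF, 50 °C; then 14, THF, 0 °C to rt
Reagents that add atoms: none
Why: In this Weinreb ketone synthesis the aryl Grignard reagent adds only once to the N-methoxy-N-methylamide, the ketone appears only on work-up so the α-silyloxy centre should not epimerise, and the ring A bromide does not exchange with an arylmagnesium bromide at this temperature.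

Step 9
Reactants: 17 (2R)-1-[3,4-bis(benzyloxy)phenyl]-3-[2-bromo-4,6-bis(benzyloxy)phenyl]-2-[(triisopropylsilyl)oxy]propan-1-one
Product: 18 (1R,2R)-1-[3,4-bis(benzyloxy)phenyl]-3-[2-bromo-4,6-bis(benzyloxy)phenyl]-2-[(triisopropylsilyl)oxy]propan-1-ol (syn)
Conditions: LiBH(s-Bu)3, THF, −78 °C; then NaOH, H2O2, 0 °C
Reagents that add atoms: none
Why: Felkin–Anh-controlled ketone reduction, with the bulky non-chelating silyloxy group anti to the incoming bulky hydride and attack passing the α-hydrogen, should give the syn (1R,2R) alcohol, so the new carbinol centre (the future C2) is set by 1,2-induction from the silyloxy-bearing carbon.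

Step 10
Reactants: 18 (1R,2R)-1-[3,4-bis(benzyloxy)phenyl]-3-[2-bromo-4,6-bis(benzyloxy)phenyl]-2-[(triisopropylsilyl)oxy]propan-1-ol
Product: 19 (2R,3R)-5,7-bis(benzyloxy)-2-[3,4-bis(benzyloxy)phenyl]-3-[(triisopropylsilyl)oxy]chromane
Conditions: CuI (10 mol%), 3,4,7,8-tetramethyl-1,10-phenanthroline (20 mol%), Cs2CO3 (2 equiv), 4 Å MS, toluene (0.05 M), 110 °C, argon
Reagents that add atoms: none
Why: Cs2CO3 generates the benzylic alkoxide, which binds phenanthroline-ligated monovalent copper; this copper alkoxide activates the ortho C–Br bond of ring A (oxidative addition to an aryl trivalent copper species), and C–O reductive elimination forms O1–C8a and returns monovalent copper. The closest known reaction type is the Ullmann-type copper-catalysed O-arylation of aliphatic alcohols with aryl halides, used intramolecularly to make chromans. Ring C closes in a six-membered, formally 6-exo mode at the sp2 carbon C8a through a seven-membered cupracycle. No stereocentre is formed and no bond at C2 or C3 is broken, so the (1R,2R) syn pair is carried with retention into the (2R,3R) cis chroman. The step needs site selectivity between O1 and O3 and cyclisation in preference to hydrodebromination or oxidation of the alkoxide; the first is secured by the triisopropylsilyl ether on O3, which is too bulky to migrate to the neighbouring alkoxide and leaves only the benzylic oxygen able to reach C8a, the second by the mild carbonate base, exclusion of oxygen and water, and dilution.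

Step 11
Reactants: 19 (2R,3R)-5,7-bis(benzyloxy)-2-[3,4-bis(benzyloxy)phenyl]-3-[(triisopropylsilyl)oxy]chromane
Product: 20 (2R,3R)-5,7-bis(benzyloxy)-2-[3,4-bis(benzyloxy)phenyl]chroman-3-ol (5,7,3',4'-tetra-O-benzylepicatechin)
Conditions: n-Bu4NF, THF, rt to 45 °C
Reagents that add atoms: none
Why: Fluoride-mediated desilylation frees O3 without affecting aryl benzyl ethers or the chroman, and no base-labile group is present at this stage.

Step 12
Reactants: 21 3,5-dihydroxy-4-methoxybenzoic acid
Product: 23 3,5-bis(benzyloxy)-4-methoxybenzoic acid, via benzyl ester 22 (not isolated)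
Conditions: BnBr (3.3 equiv), K2CO3, DMF, 60 °C; then NaOH, MeOH/H2O, 70 °C; HCl to pH 2
Reagents that add atoms: benzyl bromide BrCc1ccccc1; sodium hydroxide [Na+].[OH-] (one carboxyl oxygen)
Why: Williamson O-benzylation of both phenols with concomitant benzyl ester formation, followed by saponification of that ester, is the usual preparation of benzyl-protected gallic acids and leaves the 4-methoxy group untouched.

Step 13
Reactants: 20 (2R,3R)-5,7-bis(benzyloxy)-2-[3,4-bis(benzyloxy)phenyl]chroman-3-ol; 23 3,5-bis(benzyloxy)-4-methoxybenzoic acid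
Product: 24 (2R,3R)-5,7-bis(benzyloxy)-2-[3,4-bis(benzyloxy)phenyl]chroman-3-yl 3,5-bis(benzyloxy)-4-methoxybenzoate
Conditions: DCC, DMAP, CH2Cl2, rt
Reagents that add atoms: none
Why: Steglich esterification is the established way to acylate the axial 3-hydroxyl of benzyl-protected epicatechins with benzyl-protected gallic acids, and it takes place at oxygen with retention at C3.

Step 14
Reactants: 24 (2R,3R)-5,7-bis(benzyloxy)-2-[3,4-bis(benzyloxy)phenyl]chroman-3-yl 3,5-bis(benzyloxy)-4-methoxybenzoate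
Product: 25 (2R,3R)-2-(3,4-dihydroxyphenyl)-5,7-dihydroxychroman-3-yl 3,5-dihydroxy-4-methoxybenzoate [epicatechin 3-O-(4-O-methylgallate)]
Conditions: H2 (1 atm), Pd(OH)2/C, THF/MeOH, rt
Reagents that add atoms: none
Why: Catalytic hydrogenolysis should cleave all six O-benzyl groups under neutral conditions that spare the aryl methyl ether, the ester and both stereocentres, provided the reaction is stopped at full debenzylation so that the benzylic C2–O1 bond is not reduced.

Compound list
1 | 1,3-bis(benzyloxy)-5-bromobenzene | Brc1cc(OCc2ccccc2)cc(OCc2ccccc2)c1 | starting material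
2 | N-[2-bromo-4,6-bis(benzyloxy)benzylidene]-N-methylmethanaminium dichlorophosphate | C[N+](C)=Cc1c(Br)cc(OCc2ccccc2)cc1OCc1ccccc1.[O-]P(=O)(Cl)Cl | intermediate
3 | 2-bromo-4,6-bis(benzyloxy)benzaldehyde | O=Cc1c(Br)cc(OCc2ccccc2)cc1OCc1ccccc1 | intermediate
4 | [2-bromo-4,6-bis(benzyloxy)phenyl]methanol | OCc1c(Br)cc(OCc2ccccc2)cc1OCc1ccccc1 | intermediate
5 | 2-bromo-4,6-bis(benzyloxy)benzyl bromide | BrCc1c(Br)cc(OCc2ccccc2)cc1OCc1ccccc1 | intermediate
6 | glycolic acid | OCC(=O)O | starting material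
7 | triisopropylsilyl 2-[(triisopropylsilyl)oxy]acetate | CC(C)[Si](C(C)C)(C(C)C)OCC(=O)O[Si](C(C)C)(C(C)C)C(C)C | intermediate
8 | 2-[(triisopropylsilyl)oxy]acetic acid | CC(C)[Si](C(C)C)(C(C)C)OCC(=O)O | intermediate
9 | (S)-4-benzyl-1,3-oxazolidin-2-one | O=C1N[C@@H](Cc2ccccc2)CO1 | starting material
10 | pivalic 2-[(triisopropylsilyl)oxy]acetic anhydride | CC(C)[Si](C(C)C)(C(C)C)OCC(=O)OC(=O)C(C)(C)C | intermediate
11 | (S)-4-benzyl-3-{2-[(triisopropylsilyl)oxy]acetyl}-1,3-oxazolidin-2-one | CC(C)[Si](C(C)C)(C(C)C)OCC(=O)N1C(=O)OC[C@@H]1Cc1ccccc1 | intermediate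
12 | sodium (Z)-enolate of 11 | [Na+].[O-]/C(=C\O[Si](C(C)C)(C(C)C)C(C)C)N1C(=O)OC[C@@H]1Cc1ccccc1 | intermediate
13 | (4S)-4-benzyl-3-{(2R)-3-[2-bromo-4,6-bis(benzyloxy)phenyl]-2-[(triisopropylsilyl)oxy]propanoyl}-1,3-oxazolidin-2-one | O=C([C@@H](Cc1c(Br)cc(OCc2ccccc2)cc1OCc1ccccc1)O[Si](C(C)C)(C(C)C)C(C)C)N1C(=O)OC[C@@H]1Cc1ccccc1 | intermediate
14 | (2R)-3-[2-bromo-4,6-bis(benzyloxy)phenyl]-N-methoxy-N-methyl-2-[(triisopropylsilyl)oxy]propanamide | CON(C)C(=O)[C@@H](Cc1c(Br)cc(OCc2ccccc2)cc1OCc1ccccc1)O[Si](C(C)C)(C(C)C)C(C)C | intermediate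
15 | 4-bromo-1,2-bis(benzyloxy)benzene | Brc1ccc(OCc2ccccc2)c(OCc2ccccc2)c1 | starting material
16 | [3,4-bis(benzyloxy)phenyl]magnesium bromide | Br[Mg]c1ccc(OCc2ccccc2)c(OCc2ccccc2)c1 | intermediate
17 | (2R)-1-[3,4-bis(benzyloxy)phenyl]-3-[2-bromo-4,6-bis(benzyloxy)phenyl]-2-[(triisopropylsilyl)oxy]propan-1-one | O=C(c1ccc(OCc2ccccc2)c(OCc2ccccc2)c1)[C@@H](Cc1c(Br)cc(OCc2ccccc2)cc1OCc1ccccc1)O[Si](C(C)C)(C(C)C)C(C)C | intermediate
18 | (1R,2R)-1-[3,4-bis(benzyloxy)phenyl]-3-[2-bromo-4,6-bis(benzyloxy)phenyl]-2-[(triisopropylsilyl)oxy]propan-1-ol | CC(C)[Si](C(C)C)(C(C)C)O[C@H](Cc1c(Br)cc(OCc2ccccc2)cc1OCc1ccccc1)[C@H](O)c1ccc(OCc2ccccc2)c(OCc2ccccc2)c1 | intermediate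
19 | (2R,3R)-5,7-bis(benzyloxy)-2-[3,4-bis(benzyloxy)phenyl]-3-[(triisopropylsilyl)oxy]chromane | CC(C)[Si](C(C)C)(C(C)C)O[C@@H]1Cc2c(OCc3ccccc3)cc(OCc3ccccc3)cc2O[C@@H]1c1ccc(OCc2ccccc2)c(OCc2ccccc2)c1 | intermediate
20 | (2R,3R)-5,7-bis(benzyloxy)-2-[3,4-bis(benzyloxy)phenyl]chroman-3-ol | O[C@@H]1Cc2c(OCc3ccccc3)cc(OCc3ccccc3)cc2O[C@@H]1c1ccc(OCc2ccccc2)c(OCc2ccccc2)c1 | intermediate
21 | 3,5-dihydroxy-4-methoxybenzoic acid | COc1c(O)cc(C(=O)O)cc1O | starting material
22 | benzyl 3,5-bis(benzyloxy)-4-methoxybenzoate | COc1c(OCc2ccccc2)cc(C(=O)OCc2ccccc2)cc1OCc1ccccc1 | intermediate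
23 | 3,5-bis(benzyloxy)-4-methoxybenzoic acid | COc1c(OCc2ccccc2)cc(C(=O)O)cc1OCc1ccccc1 | intermediate
24 | (2R,3R)-5,7-bis(benzyloxy)-2-[3,4-bis(benzyloxy)phenyl]chroman-3-yl 3,5-bis(benzyloxy)-4-methoxybenzoate | COc1c(OCc2ccccc2)cc(C(=O)O[C@@H]2Cc3c(OCc4ccccc4)cc(OCc4ccccc4)cc3O[C@@H]2c2ccc(OCc3ccccc3)c(OCc3ccccc3)c2)cc1OCc1ccccc1 | intermediate
25 | (2R,3R)-2-(3,4-dihydroxyphenyl)-5,7-dihydroxychroman-3-yl 3,5-dihydroxy-4-methoxybenzoate | COc1c(O)cc(C(=O)O[C@@H]2Cc3c(O)cc(O)cc3O[C@@H]2c2ccc(O)c(O)c2)cc1O | target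

Total step count: 14.
Longest linear sequence: 11 steps (steps 1, 2, 3, 6, 7, 8, 9, 10, 11, 13 and 14, counted from 1).

Steps most likely to fail

Step 10. Activation of the electron-rich, ortho-substituted aryl bromide may be slow, so that hydrodebromination or oxidation of the benzylic alkoxide takes over. The fallback closes ring C at the other ether bond, C2–O1, and sets out from ketone 17. Miyaura borylation (B2pin2, PdCl2(dppf), KOAc, dioxane, 80 °C) should give the aryl pinacol boronate F1, and oxidation with NaBO3 in THF/H2O the phenol ketone F2. Reductive etherification with Et3SiH and BF3·OEt2 in CH2Cl2 at −78 °C to −40 °C then lets the phenol add to the ketone, and the cyclic oxocarbenium ion is reduced by hydride delivery anti to the C3 silyloxy group. This should give the 2,3-cis chroman, and the route is rejoined at 19.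

Step 6. The glycolate enolate may decompose (loss of the oxazolidinone) before it is alkylated by the hindered and labile benzylic bromide. The fallback forms the same C–C bond by an aldol reaction followed by deoxygenation and sets out from aldehyde 3 and acid 8. Acid 8 is coupled under the conditions of step 5 with (R)-4-benzyl-1,3-oxazolidin-2-one to the enantiomeric glycolyl imide F3. The other auxiliary is needed because boron aldol addition and enolate alkylation take opposite enolate faces. A boron-mediated Evans syn aldol reaction (n-Bu2BOTf, i-Pr2NEt, CH2Cl2, −78 °C to 0 °C) with 3 should give the syn aldol adduct F4. Ionic hydrogenation of its electron-rich benzylic alcohol (Et3SiH, CF3CO2H, CH2Cl2, 0 °C) should give the deoxygenated imide F5 with the (R) configuration at the silyloxy carbon. Transamination as in step 7 rejoins the route at 14.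

Step 7. The aluminium amide may attack the ring carbonyl of the hindered imide and open the auxiliary instead of releasing it. The fallback separates cleavage and amide formation and sets out from 13. Hydrolysis with LiOH and H2O2 in THF/H2O at 0 °C should give the carboxylic acid F6, and carbodiimide coupling (EDC·HCl, HOBt, MeNH(OMe)·HCl, i-Pr2NEt, CH2Cl2) rejoins the route at 14.

Further compounds
F1 | step 10 | (2R)-1-[3,4-bis(benzyloxy)phenyl]-3-[2,4-bis(benzyloxy)-6-(4,4,5,5-tetramethyl-1,3,2-dioxaborolan-2-yl)phenyl]-2-[(triisopropylsilyl)oxy]propan-1-one | O=C(c1ccc(OCc2ccccc2)c(OCc2ccccc2)c1)[C@@H](Cc1c(B2OC(C)(C)C(C)(C)O2)cc(OCc2ccccc2)cc1OCc1ccccc1)O[Si](C(C)C)(C(C)C)C(C)C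
F2 | step 10 | (2R)-1-[3,4-bis(benzyloxy)phenyl]-3-[2,4-bis(benzyloxy)-6-hydroxyphenyl]-2-[(triisopropylsilyl)oxy]propan-1-one | O=C(c1ccc(OCc2ccccc2)c(OCc2ccccc2)c1)[C@@H](Cc1c(O)cc(OCc2ccccc2)cc1OCc1ccccc1)O[Si](C(C)C)(C(C)C)C(C)C
F3 | step 6 | (R)-4-benzyl-3-{2-[(triisopropylsilyl)oxy]acetyl}-1,3-oxazolidin-2-one | CC(C)[Si](C(C)C)(C(C)C)OCC(=O)N1C(=O)OC[C@H]1Cc1ccccc1
F4 | step 6 | (4R)-4-benzyl-3-{(2R,3S)-3-[2-bromo-4,6-bis(benzyloxy)phenyl]-3-hydroxy-2-[(triisopropylsilyl)oxy]propanoyl}-1,3-oxazolidin-2-one | O=C([C@@H]([C@@H](O)c1c(Br)cc(OCc2ccccc2)cc1OCc1ccccc1)O[Si](C(C)C)(C(C)C)C(C)C)N1C(=O)OC[C@H]1Cc1ccccc1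
F5 | step 6 | (4R)-4-benzyl-3-{(2R)-3-[2-bromo-4,6-bis(benzyloxy)phenyl]-2-[(triisopropylsilyl)oxy]propanoyl}-1,3-oxazolidin-2-one | O=C([C@@H](Cc1c(Br)cc(OCc2ccccc2)cc1OCc1ccccc1)O[Si](C(C)C)(C(C)C)C(C)C)N1C(=O)OC[C@H]1Cc1ccccc1
F6 | step 7 | (2R)-3-[2-bromo-4,6-bis(benzyloxy)phenyl]-2-[(triisopropylsilyl)oxy]propanoic acid | OC(=O)[C@@H](Cc1c(Br)cc(OCc2ccccc2)cc1OCc1ccccc1)O[Si](C(C)C)(C(C)C)C(C)C
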